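**Retrosynthetic overview**

1. The 1,2-dioxan-3-ol is the closed form of a γ-hydroperoxy methyl ketone; the dioxane ring is closed last by 6-endo peroxymercuration of an (E)-C5=C6 alkene by a C3 gem-dihydroperoxide, the C4 methyl group relaying its configuration to C6.
2. The (E)-alkene and the side-chain stereocentre come from a Claisen rearrangement of an allyl (E)-propenyl ether at a C5 carbinol; the phenylalkyl chain follows by Wittig reaction and selective hydrogenation.
3. C3–C4–C5–C6 is assembled as a cyclobutanone from a ketene (C3=C6) and a chiral (Z)-propenyl ether (C4=C5); a Grob fragmentation then cuts C3–C6, leaving the acetyl group, the C4/C5 stereocentres and an isopropenyl group.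
4. Enabling feature: in the dioxane ring the hemiketal carbon C3 (a latent acetyl carbon) and the peroxide-bearing quaternary carbon C6 both sit on the C4–C5 unit and are joined to each other only through O1–O2, so C3 and C6 can be the two carbons of one ketene and C4–C5 an enol ether.
5. Ring order: cyclobutanone (temporary, opened in step 8), then the 1,2-dioxane; the benzene ring is bought.

Key step: step 5

Remark: C3–C6 denote the dioxane ring atoms of the target; alcohol 1, boronate 16 and bromide 19 are taken as purchasable, and the face selectivity assigned in step 5 rests on the usual conformational model of 1-arylethyl enol ethers (the enantiomer of 1 would be used if the sense proves opposite).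

**Step 1**
Reactants: 1 (1S)-1-[2,4,6-tri(propan-2-yl)phenyl]ethanol; 2 allyl bromide
Product: 3 2-[(1S)-1-(prop-2-en-1-yloxy)ethyl]-1,3,5-tri(propan-2-yl)benzene
Conditions: NaH, DMF, 0 to 23 °C
Reagents that add atoms: none
Why: Williamson etherification of the hindered alkoxide with a reactive allylic bromide; the C–O bond at the stereocentre is untouched, so S is retained.

**Step 2**
Reactants: 3
Product: 4 2-{(1S)-1-[(1Z)-prop-1-en-1-yloxy]ethyl}-1,3,5-tri(propan-2-yl)benzene
Conditions: t-BuOK (0.3 equiv), DMSO, 40 °C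
Reagents that add atoms: none
Why: base-mediated allyl-to-propenyl ether isomerisation, which should give the Z enol ether because the potassium-bridged oxyallyl anion is protonated from its cis form.

**Step 3**
Reactants: 5 methyl 3-hydroxy-2-methylpropanoate (racemic)
Product: 6 methyl 3-{[tert-butyl(diphenyl)silyl]oxy}-2-methylpropanoate (racemic)
Conditions: t-BuPh2SiCl, imidazole, DMF, 23 °C
Reagents that add atoms: tert-butyl(chloro)diphenylsilane, CC(C)(C)[Si](Cl)(c1ccccc1)c1ccccc1
Why: silylation of the primary alcohol; the robust silyl ether is chosen to survive acid chloride and ketene formation.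

**Step 4**
Reactants: 6
Product: 7 3-{[tert-butyl(diphenyl)silyl]oxy}-2-methylpropanoic acid (racemic)
Conditions: LiOH, THF/H2O, 23 °C; then 1 M HCl
Reagents that add atoms: lithium hydroxide, [Li+].[OH-]
Why: ester saponification; the racemic α-centre is of no consequence because it becomes the sp2 ketene carbon.

**Step 5**
Reactants: 7 the acid; 4 the (Z)-enol ether
Product: 10 (3S,4R)-2-({[tert-butyl(diphenyl)silyl]oxy}methyl)-2,4-dimethyl-3-{(1S)-1-[2,4,6-tri(propan-2-yl)phenyl]ethoxy}cyclobutan-1-one (both C2 epimers), via acid chloride 8 (not isolated), via ketene 9 (not isolated)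
Conditions: (COCl)2, DMF (cat.), CH2Cl2, 0 to 23 °C, solvent exchange; then slow addition to 4, Et3N, toluene, 80 °C
Reagents that add atoms: none
Why: Et3N dehydrochlorinates 8 to the dialkylketene 9, which undergoes a thermal, concerted but asynchronous [2+2] cycloaddition with 4 (ketene antarafacial, alkene suprafacial), the nucleophilic methyl-bearing carbon of 4 bonding to the ketene carbonyl carbon and the ketene α-carbon closing onto the O-bearing carbon. The closest known reaction types are the stereospecific cycloaddition of disubstituted ketenes with cis-propenyl ethers and the auxiliary-controlled cycloaddition of ketenes with enol ethers of chiral 1-arylethanols. The four-membered ring closes in this single suprafacial addition across the enol ether, so both new C–C bonds arrive on one alkene face and the Z geometry becomes the cis relation of the 4-methyl and 3-alkoxy groups. The absolute configuration at ring C3 and C4 is controlled by the (S)-1-arylethyl group: in the s-trans enol ether with the carbinol C–H eclipsing the vinyl C–O bond the triisopropylphenyl ring covers one face, and the ketene should add to the face carrying the small methyl group, which corresponds to 3S,4R. The step needs regioselectivity (secured by the oxygen donor), retention of alkene geometry (secured by the non-polar medium, which disfavours a long-lived zwitterion) and face selectivity (secured by the auxiliary); the configuration at ring C2 is uncontrolled but is erased in step 8. Slow addition of excess acid chloride compensates for ketene dimerisation.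

**Step 6**
Reactants: 10
Product: 11 (3S,4R)-2-(hydroxymethyl)-2,4-dimethyl-3-{(1S)-1-[2,4,6-tri(propan-2-yl)phenyl]ethoxy}cyclobutan-1-one (both C2 epimers)
Conditions: HF·pyridine, THF/pyridine, 0 to 23 °C
Reagents that add atoms: none
Why: fluoride-induced Si–O cleavage under non-basic conditions, so that the 3-alkoxycyclobutanone suffers neither β-elimination nor retro-aldol loss of formaldehyde.

**Step 7**
Reactants: 11
Product: 12 [(3R,4S)-1,3-dimethyl-2-oxo-4-{(1S)-1-[2,4,6-tri(propan-2-yl)phenyl]ethoxy}cyclobutyl]methyl 4-methylbenzenesulfonate (both epimers at the quaternary carbon)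
Conditions: TsCl, pyridine, DMAP (cat.), CH2Cl2, 0 °C
Reagents that add atoms: 4-methylbenzenesulfonyl chloride, Cc1ccc(cc1)S(Cl)(=O)=O
Why: sulfonylation of the primary alcohol installs the nucleofuge for the fragmentation; the neighbouring carbon is quaternary, so E1cB loss of tosylate cannot occur.

**Step 8**
Reactants: 12
Product: 14 (3R,4S)-3,5-dimethyl-4-{(1S)-1-[2,4,6-tri(propan-2-yl)phenyl]ethoxy}hex-5-en-2-one, via lithium cyclobutanolate 13 (not isolated)
Conditions: MeLi (1.05 equiv), THF, −78 °C; then 0 °C
Reagents that add atoms: methyllithium, [Li]C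
Why: 1,2-addition to the strained ketone gives a tertiary alkoxide that undergoes a strain-driven Grob fragmentation (alkoxide, ring bond between the former ketene carbons and exocyclic CH2–OTs antiperiplanar), unveiling the methyl ketone and the isopropenyl group without touching the two stereocentres; both C2 epimers converge.

**Step 9**
Reactants: 14
Product: 15 (3R,4S)-4-hydroxy-3,5-dimethylhex-5-en-2-one
Conditions: CF3CO2H (10 vol %), CH2Cl2, 0 °C, short contact; NaHCO3
Reagents that add atoms: none
Why: SN1 acidolysis of the hindered, highly stabilised benzylic ether; the C–O bond at the carbinol stereocentre is not broken, so its configuration is retained.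

**Step 10**
Reactants: 15; 16 4,4,5,5-tetramethyl-2-[(1E)-prop-1-en-1-yl]-1,3,2-dioxaborolane
Product: 18 (2S,4E,6R)-2,4,6-trimethyl-7-oxooct-4-enal, via allyl propenyl ether 17 (not isolated)
Conditions: Cu(OAc)2 (2 equiv), Et3N, 4 Å molecular sieves, CH2Cl2, 23 °C; filter; toluene, 110 °C
Reagents that add atoms: none
Why: Chan–Lam-type O-alkenylation with retention of the E geometry, then Claisen rearrangement through a chair transition state with the carbinol substituent equatorial, which fixes the E trisubstituted alkene and transfers the carbinol configuration to the new α-methyl stereocentre (2S).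

**Step 11**
Reactants: 19 (7-bromoheptyl)benzene
Product: 20 triphenyl(7-phenylheptyl)phosphonium bromide
Conditions: PPh3, MeCN, reflux
Reagents that add atoms: triphenylphosphine, c1ccc(cc1)P(c1ccccc1)c1ccccc1
Why: SN2 quaternisation of the phosphine by the primary bromide.

**Step 12**
Reactants: 18; 20
Product: 22 (3R,4E,7S,8Z)-3,5,7-trimethyl-15-phenylpentadeca-4,8-dien-2-one, via phosphorus ylide 21 (not isolated)
Conditions: NaN(SiMe3)2, THF, −78 °C; then 18, −78 to 0 °C
Reagents that add atoms: none
Why: Wittig olefination of the aldehyde by the unstabilised ylide, much faster than attack on or deprotonation of the hindered methyl ketone at low temperature; the new alkene geometry is irrelevant.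

**Step 13**
Reactants: 22
Product: 23 (3R,4E,7R)-3,5,7-trimethyl-15-phenylpentadec-4-en-2-one
Conditions: H2 (1 atm), RhCl(PPh3)3 (5 mol %), benzene/EtOH, 23 °C
Reagents that add atoms: none
Why: homogeneous hydrogenation that reduces the cis-disubstituted alkene far faster than the trisubstituted one; no stereocentre is touched (the descriptor at C7 changes only by priority rules).

**Step 14**
Reactants: 23
Product: 24 (3R,4E,7R)-2,2-dihydroperoxy-3,5,7-trimethyl-15-phenylpentadec-4-ene
Conditions: H2O2 (anhydrous, in Et2O, excess), H3PMo12O40 (cat.), 23 °C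
Reagents that add atoms: hydrogen peroxide, OO
Why: acid-catalysed peroxyketalisation of the ketone to the gem-dihydroperoxide, which removes the carbonyl group (and with it the enolisable C4–H) before the cyclisation.

**Step 15**
Reactants: 24
Product: 26 5-bromomercurio-3-hydroperoxy-3,4,6-trimethyl-6-[(2R)-2-methyl-10-phenyldecyl]-1,2-dioxane (C4 and C6 as in the target; HgBr equatorial and trans to O1; both C3 epimers), via acetoxymercurial 25 (not isolated)
Conditions: Hg(OAc)2, HClO4 (cat.), CH2Cl2, 0 °C; then aq. KBr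
Reagents that add atoms: mercury diacetate, CC(=O)O[Hg]OC(C)=O; potassium bromide, [K+].[Br-]
Why: intramolecular peroxymercuration (anti addition), closing the dioxane in the 6-endo mode because the mercurinium ion opens at the fully substituted C6; in the chair transition state the C6 methyl group (cis to C4 on the E alkene) is axial, so the C4 methyl group goes equatorial to avoid a 1,3-diaxial methyl–methyl contact and oxygen is delivered to the face that makes C6 S.

**Step 16**
Reactants: 26
Product: 27 5-bromomercurio-3,4,6-trimethyl-6-[(2R)-2-methyl-10-phenyldecyl]-1,2-dioxan-3-ol (C3, C4 and C6 as in the target)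
Conditions: Me2S, CH2Cl2, −20 to 0 °C
Reagents that add atoms: none
Why: chemoselective deoxygenation of the hydroperoxide by the sulfide (the dialkyl peroxide bridge is inert); the hemiketal should equilibrate through the open hydroperoxy ketone to the anomer with axial OH and equatorial methyl (anomeric effect), that is 3S.

**Step 17**
Reactants: 27
Product: 28 (3S,4R,6S)-3,4,6-trimethyl-6-[(2R)-2-methyl-10-phenyldecyl]-1,2-dioxan-3-ol
Conditions: Bu3SnH (1.1 equiv), toluene, 0 to 23 °C
Reagents that add atoms: none
Why: radical-chain hydrodemercuration via the alkylmercury hydride; the C5 ring radical is poorly aligned for intramolecular attack on the O–O bond and is quenched by hydrogen transfer, which removes the C5 stereocentre and leaves C3, C4 and C6 untouched.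

**Compound list**

1 | (1S)-1-[2,4,6-tri(propan-2-yl)phenyl]ethanol | C[C@H](O)c1c(C(C)C)cc(C(C)C)cc1C(C)C | starting material
2 | allyl bromide | C=CCBr | starting material
3 | 2-[(1S)-1-(prop-2-en-1-yloxy)ethyl]-1,3,5-tri(propan-2-yl)benzene | C=CCO[C@@H](C)c1c(C(C)C)cc(C(C)C)cc1C(C)C | intermediate
4 | 2-{(1S)-1-[(1Z)-prop-1-en-1-yloxy]ethyl}-1,3,5-tri(propan-2-yl)benzene | C/C=C\O[C@@H](C)c1c(C(C)C)cc(C(C)C)cc1C(C)C | intermediate
5 | methyl 3-hydroxy-2-methylpropanoate (racemic) | COC(=O)C(C)CO | starting material
6 | methyl 3-{[tert-butyl(diphenyl)silyl]oxy}-2-methylpropanoate (racemic) | COC(=O)C(C)CO[Si](c1ccccc1)(c1ccccc1)C(C)(C)C | intermediate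
7 | 3-{[tert-butyl(diphenyl)silyl]oxy}-2-methylpropanoic acid (racemic) | OC(=O)C(C)CO[Si](c1ccccc1)(c1ccccc1)C(C)(C)C | intermediate
8 | 3-{[tert-butyl(diphenyl)silyl]oxy}-2-methylpropanoyl chloride | ClC(=O)C(C)CO[Si](c1ccccc1)(c1ccccc1)C(C)(C)C | intermediate (not isolated)
9 | 3-{[tert-butyl(diphenyl)silyl]oxy}-2-methylprop-1-en-1-one (ketene) | O=C=C(C)CO[Si](c1ccccc1)(c1ccccc1)C(C)(C)C | intermediate (not isolated)
10 | (3S,4R)-2-({[tert-butyl(diphenyl)silyl]oxy}methyl)-2,4-dimethyl-3-{(1S)-1-[2,4,6-tri(propan-2-yl)phenyl]ethoxy}cyclobutan-1-one, C2 epimers | O=C1[C@H](C)[C@H](O[C@@H](C)c2c(C(C)C)cc(C(C)C)cc2C(C)C)C1(C)CO[Si](c3ccccc3)(c4ccccc4)C(C)(C)C | intermediate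
11 | (3S,4R)-2-(hydroxymethyl)-2,4-dimethyl-3-{(1S)-1-[2,4,6-tri(propan-2-yl)phenyl]ethoxy}cyclobutan-1-one, C2 epimers | O=C1[C@H](C)[C@H](O[C@@H](C)c2c(C(C)C)cc(C(C)C)cc2C(C)C)C1(C)CO | intermediate
12 | [(3R,4S)-1,3-dimethyl-2-oxo-4-{(1S)-1-[2,4,6-tri(propan-2-yl)phenyl]ethoxy}cyclobutyl]methyl 4-methylbenzenesulfonate, C1 epimers | O=C1[C@H](C)[C@H](O[C@@H](C)c2c(C(C)C)cc(C(C)C)cc2C(C)C)C1(C)COS(=O)(=O)c3ccc(C)cc3 | intermediate
13 | lithium (3S,4R)-1,2,4-trimethyl-2-[(tosyloxy)methyl]-3-{(1S)-1-[2,4,6-tri(propan-2-yl)phenyl]ethoxy}cyclobutan-1-olate, C1 and C2 epimers | [Li+].[O-]C1(C)[C@H](C)[C@H](O[C@@H](C)c2c(C(C)C)cc(C(C)C)cc2C(C)C)C1(C)COS(=O)(=O)c3ccc(C)cc3 | intermediate (not isolated)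
14 | (3R,4S)-3,5-dimethyl-4-{(1S)-1-[2,4,6-tri(propan-2-yl)phenyl]ethoxy}hex-5-en-2-one | CC(=O)[C@H](C)[C@H](O[C@@H](C)c1c(C(C)C)cc(C(C)C)cc1C(C)C)C(C)=C | intermediate
15 | (3R,4S)-4-hydroxy-3,5-dimethylhex-5-en-2-one | CC(=O)[C@H](C)[C@H](O)C(C)=C | intermediate
16 | 4,4,5,5-tetramethyl-2-[(1E)-prop-1-en-1-yl]-1,3,2-dioxaborolane | C/C=C/B1OC(C)(C)C(C)(C)O1 | starting material
17 | (3R,4S)-3,5-dimethyl-4-[(1E)-prop-1-en-1-yloxy]hex-5-en-2-one | CC(=O)[C@H](C)[C@H](O/C=C/C)C(C)=C | intermediate (not isolated)
18 | (2S,4E,6R)-2,4,6-trimethyl-7-oxooct-4-enal | CC(=O)[C@H](C)/C=C(\C)C[C@H](C)C=O | intermediate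
19 | (7-bromoheptyl)benzene | BrCCCCCCCc1ccccc1 | starting material
20 | triphenyl(7-phenylheptyl)phosphonium bromide | [Br-].c1ccccc1CCCCCCC[P+](c1ccccc1)(c1ccccc1)c1ccccc1 | intermediate
21 | triphenyl(7-phenylheptylidene)phosphorane | c1ccccc1CCCCCCC=P(c1ccccc1)(c1ccccc1)c1ccccc1 | intermediate (not isolated)
22 | (3R,4E,7S,8Z)-3,5,7-trimethyl-15-phenylpentadeca-4,8-dien-2-one | CC(=O)[C@H](C)/C=C(\C)C[C@H](C)/C=C\CCCCCCc1ccccc1 | intermediate
23 | (3R,4E,7R)-3,5,7-trimethyl-15-phenylpentadec-4-en-2-one | CC(=O)[C@H](C)/C=C(\C)C[C@H](C)CCCCCCCCc1ccccc1 | intermediate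
24 | (3R,4E,7R)-2,2-dihydroperoxy-3,5,7-trimethyl-15-phenylpentadec-4-ene | CC(OO)(OO)[C@H](C)/C=C(\C)C[C@H](C)CCCCCCCCc1ccccc1 | intermediate
25 | 5-acetoxymercurio-3-hydroperoxy-3,4,6-trimethyl-6-[(2R)-2-methyl-10-phenyldecyl]-1,2-dioxane (C4, C6 as in target; Hg trans to O1; C3 epimers) | C[C@H](CCCCCCCCc1ccccc1)C[C@@]1(C)[C@H]([Hg]OC(C)=O)[C@@H](C)C(C)(OO)OO1 | intermediate (not isolated)
26 | 5-bromomercurio-3-hydroperoxy-3,4,6-trimethyl-6-[(2R)-2-methyl-10-phenyldecyl]-1,2-dioxane (C4, C6 as in target; Hg trans to O1; C3 epimers) | C[C@H](CCCCCCCCc1ccccc1)C[C@@]1(C)[C@H]([Hg]Br)[C@@H](C)C(C)(OO)OO1 | intermediate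
27 | 5-bromomercurio-3,4,6-trimethyl-6-[(2R)-2-methyl-10-phenyldecyl]-1,2-dioxan-3-ol (C3, C4, C6 as in target) | C[C@H](CCCCCCCCc1ccccc1)C[C@@]1(C)[C@H]([Hg]Br)[C@@H](C)[C@@](C)(O)OO1 | intermediate
28 | (3S,4R,6S)-3,4,6-trimethyl-6-[(2R)-2-methyl-10-phenyldecyl]-1,2-dioxan-3-ol | C[C@H](CCCCCCCCc1ccccc1)C[C@@]1(C)C[C@@H](C)[C@@](C)(O)OO1 | target

**Totals and risks**

Total step count: 17. Longest linear sequence: 14 (steps 3–10 and 12–17).

Step 5 (cycloaddition). What may go wrong: cycloaddition at the hindered enol ether that is slow relative to ketene dimerisation, and incomplete face discrimination. Fallback: replace the neutral ketene by a far more electrophilic keteniminium ion. Setting out from 7, the acid chloride 8 is condensed with pyrrolidine to 1-(3-{[tert-butyl(diphenyl)silyl]oxy}-2-methylpropanoyl)pyrrolidine F1. (CF3SO2)2O and 2,6-di-tert-butyl-4-methylpyridine in CH2Cl2 convert it into the keteniminium triflate F2, which should add to 4 at low temperature to give the cyclobutaniminium triflate F3. Hydrolysis with aqueous NaHCO3 comes back to the route at 10. Face control still rests on the auxiliary of 4.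

Step 10 (O-alkenylation and Claisen rearrangement). What may go wrong: sluggish copper-mediated O-alkenylation of the hindered β-hydroxy ketone, with retro-aldol cleavage competing. Fallback: setting out from 15, acid-catalysed O-allylation with allyl 2,2,2-trichloroacetimidate (CF3SO3H cat.) gives the bis-allylic ether (3R,4S)-3,5-dimethyl-4-(prop-2-en-1-yloxy)hex-5-en-2-one F4. An iridium hydride catalyst ([IrCl(C8H14)2]2, PCy3, NaBPh4) should isomerise only the unsubstituted O-allyl group to the (E)-propenyl ether 17, and heating comes back to the route at 18.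

Step 15 (peroxymercuration). What may go wrong: competing 5-exo closure or oxidative side reactions at mercury, and leakage of the chair control that sets C6. Fallback: give up the relay and install the peroxide by a radical route. Setting out from 23, cobalt-catalysed hydroperoxysilylation (Co(acac)2, Et3SiH, O2) places the peroxy group on the more substituted alkene carbon to give (3R,7R)-3,5,7-trimethyl-15-phenyl-5-[(triethylsilyl)peroxy]pentadecan-2-one F5. Removal of silicon (HF, MeCN/H2O) frees the γ-hydroperoxy ketone, which closes to 28 together with its C6 epimer, (4R,6R)-3,4,6-trimethyl-6-[(2R)-2-methyl-10-phenyldecyl]-1,2-dioxan-3-ol F6; the two are separated by chromatography and the route comes back at 28.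

**Further compounds**

F1 | step 5 | 1-(3-{[tert-butyl(diphenyl)silyl]oxy}-2-methylpropanoyl)pyrrolidine | O=C(C(C)CO[Si](c1ccccc1)(c1ccccc1)C(C)(C)C)N1CCCC1
F2 | step 5 | 1-(3-{[tert-butyl(diphenyl)silyl]oxy}-2-methylprop-1-en-1-ylidene)pyrrolidinium trifluoromethanesulfonate | CC(CO[Si](c1ccccc1)(c1ccccc1)C(C)(C)C)=C=[N+]1CCCC1.[O-]S(=O)(=O)C(F)(F)F
F3 | step 5 | 1-[(3S,4S)-2-({[tert-butyl(diphenyl)silyl]oxy}methyl)-2,4-dimethyl-3-{(1S)-1-[2,4,6-tri(propan-2-yl)phenyl]ethoxy}cyclobutylidene]pyrrolidinium trifluoromethanesulfonate | C1(=[N+]2CCCC2)[C@H](C)[C@H](O[C@@H](C)c3c(C(C)C)cc(C(C)C)cc3C(C)C)C1(C)CO[Si](c4ccccc4)(c5ccccc5)C(C)(C)C.[O-]S(=O)(=O)C(F)(F)F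
F4 | step 10 | (3R,4S)-3,5-dimethyl-4-(prop-2-en-1-yloxy)hex-5-en-2-one | CC(=O)[C@H](C)[C@H](OCC=C)C(C)=C
F5 | step 15 | (3R,7R)-3,5,7-trimethyl-15-phenyl-5-[(triethylsilyl)peroxy]pentadecan-2-one (C5 epimers) | CC(=O)[C@H](C)CC(C)(OO[Si](CC)(CC)CC)C[C@H](C)CCCCCCCCc1ccccc1
F6 | step 15 | (4R,6R)-3,4,6-trimethyl-6-[(2R)-2-methyl-10-phenyldecyl]-1,2-dioxan-3-ol | C[C@H](CCCCCCCCc1ccccc1)C[C@]1(C)C[C@@H](C)C(C)(O)OO1
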